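## Retrosynthetic overview

1. The (E)-CH=CH bond next to the quaternary carbon is cut by a Julia–Kocienski olefination into an α-quaternary C18 aldehyde (ring half) and a C16 tetrazolyl sulfone (acyclic triene half).
2. The aldehyde's quaternary centre comes from a Sharpless epoxide, by way of a vinyl epoxide and a BF3-induced 1,2-vinyl shift. The E-allylic alcohol comes from alkyne carboalumination. The CH(Me)–ring bond comes from a Zweifel olefination of a crotonate-derived secondary boronic ester with the cyclohexenyllithium.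
3. The cyclohexene is the only ring and is made first: organocatalytic Michael addition (first stereocentre), aldol condensation, then two cuprate additions ending in a regiodefined enol triflate.
4. The sulfone comes from a Cu-catalysed sp3–sp3 union of two C4 units, both from (R)-Roche ester made with an ene-reductase. The methylidene comes from a Weinreb ketone and Tebbe methylenation. The isopropenyl CH(Me) unit comes from the same boronic ester by a second Zweifel olefination.

Assumption: for each chemocatalytic asymmetric step the catalyst antipode quoted is the one that gives the configuration drawn; if a given catalyst shows the opposite sense, its mirror image is used.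

## Route

Step 1
Reactants: 1 propanal; 2 but-3-en-2-one (methyl vinyl ketone)
Product: 3 (2R)-2-methyl-5-oxohexanal
Conditions: (S)-2-[methoxy(diphenyl)methyl]pyrrolidine (5 mol%), ethyl 3,4-dihydroxybenzoate (20 mol%), neat, 4 °C
Reagents that add atoms: none
Why: Enamine-catalysed asymmetric Michael addition; the diphenylmethyl group of the catalyst shields one face of the propanal enamine, so the enone adds to the open face and sets the (R) α-methyl centre that becomes the ring CH(Me).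

Step 2
Reactants: 3 (2R)-2-methyl-5-oxohexanal
Product: 4 (4R)-4-methylcyclohex-2-en-1-one
Conditions: LiOH·H2O (0.1 equiv), i-PrOH, rt
Reagents that add atoms: none
Why: Intramolecular aldol condensation of the methyl ketone onto the aldehyde closes the only ring of the target and moves the stereocentre to the non-acidic C4 position.

Step 3
Reactants: 4 (4R)-4-methylcyclohex-2-en-1-one
Product: 5 trimethyl{[(3S,4R)-3,4-dimethylcyclohex-1-en-1-yl]oxy}silane
Conditions: MeLi (2.2 equiv), CuI (1.1 equiv), Et2O, 0 °C; then 4, Me3SiCl, Et3N, −78 → 0 °C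
Reagents that add atoms: methyllithium (used as Me2CuLi), [Li]C; chlorotrimethylsilane, C[Si](C)(C)Cl
Why: Silyl-chloride-accelerated cuprate 1,4-addition anti to the C4 methyl group with O-silylation of the enolate; the new C3 centre is erased in step 4.

Step 4
Reactants: 5 trimethyl{[(3S,4R)-3,4-dimethylcyclohex-1-en-1-yl]oxy}silane
Product: 6 (4R)-3,4-dimethylcyclohex-2-en-1-one
Conditions: Pd(OAc)2 (10 mol%), O2 (1 atm), DMSO, rt
Reagents that add atoms: none
Why: Saegusa–Ito oxidation (palladium enolate, β-hydride elimination) regenerates the enone, now with the 3-methyl group, without touching C4.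

Step 5
Reactants: 6 (4R)-3,4-dimethylcyclohex-2-en-1-one
Product: 8 (4R)-3,3,4-trimethylcyclohex-1-en-1-yl trifluoromethanesulfonate, via lithium enolate 7 (not isolated)
Conditions: MeLi (2.2 equiv), CuI (1.1 equiv), Et2O, 0 °C; then PhNTf2, THF, 0 °C → rt
Reagents that add atoms: methyllithium (used as Me2CuLi), [Li]C; N-phenylbis(trifluoromethanesulfonimide), O=S(=O)(N(c1ccccc1)S(=O)(=O)C(F)(F)F)C(F)(F)F
Why: A second cuprate 1,4-addition builds the gem-dimethyl carbon and gives the enolate only on the C1–C2 side, which O-triflation fixes as the single enol triflate regioisomer.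

Step 6
Reactants: 8 (4R)-3,3,4-trimethylcyclohex-1-en-1-yl trifluoromethanesulfonate
Product: 9 trimethyl[(4R)-3,3,4-trimethylcyclohex-1-en-1-yl]stannane
Conditions: Me3SnSnMe3, Pd(PPh3)4 (5 mol%), LiCl, THF, 65 °C
Reagents that add atoms: hexamethylditin, C[Sn](C)(C)[Sn](C)(C)C
Why: Pd-catalysed stannylation of the enol triflate (oxidative addition, Sn–Sn transmetallation, reductive elimination) keeps the double-bond position.

Step 7
Reactants: 10 tert-butyl (2E)-but-2-enoate
Product: 11 tert-butyl (3R)-3-(4,4,5,5-tetramethyl-1,3,2-dioxaborolan-2-yl)butanoate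
Conditions: B2pin2 (1.1 equiv), CuCl (3 mol%), NaOt-Bu (5 mol%), (R)-1-[(Sp)-2-(diphenylphosphino)ferrocenyl]ethyldicyclohexylphosphine (4 mol%), MeOH (2 equiv), THF, rt
Reagents that add atoms: bis(pinacolato)diboron, CC1(C)OB(OC1(C)C)B1OC(C)(C)C(C)(C)O1
Why: Copper-catalysed asymmetric conjugate borylation; the chiral bisphosphine–copper boryl complex selects one face of the crotonate and sets the C–B stereocentre (about 90% ee or better), later transferred to both CH(Me)–C(sp2) centres made from 11.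

Step 8
Reactants: 9 trimethyl[(4R)-3,3,4-trimethylcyclohex-1-en-1-yl]stannane; 11 tert-butyl (3R)-3-(4,4,5,5-tetramethyl-1,3,2-dioxaborolan-2-yl)butanoate
Product: 14 tert-butyl (3R)-3-[(4R)-3,3,4-trimethylcyclohex-1-en-1-yl]butanoate, via vinyllithium 12 (not isolated), via lithium boronate 13 (not isolated)
Conditions: 9, MeLi (1.0 equiv), THF, −78 → 0 °C; 11, −78 °C; I2, THF, −78 °C; NaOMe, MeOH, −78 °C → rt
Reagents that add atoms: none
Why: Zweifel olefination: tin–lithium exchange, boronate formation, iodine-triggered 1,2-migration of the sec-alkyl group with retention at carbon, then methoxide-promoted elimination of boron and iodide (necessarily syn in the six-membered ring, which re-forms the ring alkene), so the C–B centre becomes the CH(Me)–ring centre unchanged.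

Step 9
Reactants: 14 tert-butyl (3R)-3-[(4R)-3,3,4-trimethylcyclohex-1-en-1-yl]butanoate
Product: 15 (3R)-3-[(4R)-3,3,4-trimethylcyclohex-1-en-1-yl]butan-1-ol
Conditions: LiAlH4, Et2O, 0 °C → rt
Reagents that add atoms: none
Why: Hydride reduction of the ester to the primary alcohol; no stereocentre is affected.

Step 10
Reactants: 15 (3R)-3-[(4R)-3,3,4-trimethylcyclohex-1-en-1-yl]butan-1-ol
Product: 16 (4R)-1-[(2R)-4-iodobutan-2-yl]-3,3,4-trimethylcyclohex-1-ene
Conditions: I2, PPh3, imidazole, CH2Cl2, 0 °C → rt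
Reagents that add atoms: iodine, II
Why: Appel-type iodination through the alkoxyphosphonium ion with SN2 displacement at the primary carbon.

Step 11
Reactants: 16 (4R)-1-[(2R)-4-iodobutan-2-yl]-3,3,4-trimethylcyclohex-1-ene
Product: 17 (4R)-1-[(2R)-hex-5-yn-2-yl]-3,3,4-trimethylcyclohex-1-ene
Conditions: lithium acetylide–ethylenediamine complex, DMSO, 0 °C → rt
Reagents that add atoms: lithium acetylide–ethylenediamine complex, [Li]C#C.NCCN
Why: SN2 alkylation of acetylide by the unhindered primary iodide gives the terminal alkyne.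

Step 12
Reactants: 17 (4R)-1-[(2R)-hex-5-yn-2-yl]-3,3,4-trimethylcyclohex-1-ene
Product: 19 (2E,6R)-3-methyl-6-[(4R)-3,3,4-trimethylcyclohex-1-en-1-yl]hept-2-en-1-ol, via alkenylalane 18 (not isolated)
Conditions: Me3Al (2.5 equiv), Cp2ZrCl2 (0.25 equiv), CH2Cl2, 0 °C → rt; then n-BuLi, THF, −78 °C; (CH2O)n, → rt
Reagents that add atoms: trimethylaluminium, C[Al](C)C; paraformaldehyde (as formaldehyde), C=O
Why: Negishi zirconium-catalysed syn-methylalumination puts methyl on the internal carbon and aluminium cis to it, and the derived alanate adds to formaldehyde with retention to give only the E-allylic alcohol.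

Step 13
Reactants: 19 (2E,6R)-3-methyl-6-[(4R)-3,3,4-trimethylcyclohex-1-en-1-yl]hept-2-en-1-ol
Product: 20 [(2S,3S)-3-methyl-3-{(3R)-3-[(4R)-3,3,4-trimethylcyclohex-1-en-1-yl]butyl}oxiran-2-yl]methanol
Conditions: Ti(Oi-Pr)4 (10 mol%), L-(+)-diethyl tartrate (12 mol%), t-BuOOH, 4 Å sieves, CH2Cl2, −20 °C
Reagents that add atoms: tert-butyl hydroperoxide, CC(C)(C)OO
Why: Sharpless asymmetric epoxidation; the titanium–tartrate complex delivers oxygen to one face of the allylic alcohol under reagent control, giving the (2S,3S) epoxide, while the ring alkene, which has no directing hydroxyl, is untouched.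

Step 14
Reactants: 20 [(2S,3S)-3-methyl-3-{(3R)-3-[(4R)-3,3,4-trimethylcyclohex-1-en-1-yl]butyl}oxiran-2-yl]methanol
Product: 21 (2R,3S)-3-methyl-3-{(3R)-3-[(4R)-3,3,4-trimethylcyclohex-1-en-1-yl]butyl}oxirane-2-carbaldehyde
Conditions: Dess–Martin periodinane, NaHCO3, CH2Cl2, 0 °C → rt
Reagents that add atoms: none
Why: Buffered Dess–Martin oxidation of the primary alcohol to the aldehyde leaves the acid-sensitive epoxide intact (the descriptor at C2 changes only through priority order).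

Step 15
Reactants: 21 (2R,3S)-3-methyl-3-{(3R)-3-[(4R)-3,3,4-trimethylcyclohex-1-en-1-yl]butyl}oxirane-2-carbaldehyde
Product: 22 (2S,3S)-3-ethenyl-2-methyl-2-{(3R)-3-[(4R)-3,3,4-trimethylcyclohex-1-en-1-yl]butyl}oxirane
Conditions: Ph3PCH3Br, KN(SiMe3)2, THF, −78 → 0 °C
Reagents that add atoms: methyltriphenylphosphonium bromide, C[P+](c1ccccc1)(c1ccccc1)c1ccccc1.[Br-]
Why: Wittig methylenation of the epoxy aldehyde gives the vinyl epoxide without touching either epoxide carbon.

Step 16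
Reactants: 22 (2S,3S)-3-ethenyl-2-methyl-2-{(3R)-3-[(4R)-3,3,4-trimethylcyclohex-1-en-1-yl]butyl}oxirane
Product: 23 (2S,5R)-2-ethenyl-2-methyl-5-[(4R)-3,3,4-trimethylcyclohex-1-en-1-yl]hexanal
Conditions: BF3·OEt2 (1.0 equiv), CH2Cl2, −78 °C
Reagents that add atoms: none
Why: Lewis-acid semipinacol (Meinwald-type) rearrangement: the epoxide opens at the tertiary carbon while the vinyl group shifts 1,2 anti to the departing oxygen, so the Sharpless centre is carried with inversion into the all-carbon quaternary centre and the former carbinol carbon becomes the aldehyde.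

Step 17
Reactants: 11 tert-butyl (3R)-3-(4,4,5,5-tetramethyl-1,3,2-dioxaborolan-2-yl)butanoate
Product: 25 tert-butyl (3R)-3,4-dimethylpent-4-enoate, via lithium boronate 24 (not isolated)
Conditions: 2-bromopropene, t-BuLi (2 equiv), THF, −78 °C; 11, −78 °C; I2, THF, −78 °C; NaOMe, MeOH, −78 °C → rt
Reagents that add atoms: 2-bromopropene, CC(Br)=C
Why: Zweifel olefination with isopropenyllithium; 1,2-migration with retention turns the C–B centre into the CH(Me)–isopropenyl centre.

Step 18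
Reactants: 25 tert-butyl (3R)-3,4-dimethylpent-4-enoate
Product: 26 (3R)-3,4-dimethylpent-4-en-1-ol
Conditions: LiAlH4, Et2O, 0 °C
Reagents that add atoms: none
Why: Hydride reduction of the ester to the primary alcohol.

Step 19
Reactants: 26 (3R)-3,4-dimethylpent-4-en-1-ol
Product: 27 (3R)-5-bromo-2,3-dimethylpent-1-ene
Conditions: CBr4, PPh3, CH2Cl2, 0 °C
Reagents that add atoms: carbon tetrabromide, BrC(Br)(Br)Br
Why: Appel bromination by SN2 displacement at the primary carbon.

Step 20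
Reactants: 28 methyl 2-(hydroxymethyl)prop-2-enoate
Product: 29 methyl (2R)-3-hydroxy-2-methylpropanoate ((R)-Roche ester)
Conditions: ene-reductase (flavin-dependent Old Yellow Enzyme family), NADH (cat.), HCO2Na, formate dehydrogenase, phosphate buffer pH 7.5, 30 °C
Reagents that add atoms: none
Why: Ene-reductase-catalysed asymmetric C=C reduction; in the active site the reduced flavin gives hydride to the β-carbon and a tyrosine protonates the α-carbon from the opposite face, giving the (R) ester in very high ee, the source of two methyl-bearing centres of the sulfone half.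

Step 21
Reactants: 29 methyl (2R)-3-hydroxy-2-methylpropanoate
Product: 30 methyl (2R)-3-[(tert-butyldiphenylsilyl)oxy]-2-methylpropanoate
Conditions: t-BuPh2SiCl, imidazole, CH2Cl2, rt
Reagents that add atoms: tert-butylchlorodiphenylsilane, CC(C)(C)[Si](Cl)(c1ccccc1)c1ccccc1
Why: Silylation of the primary alcohol gives a robust ether that survives the Grignard, methylenation and coupling steps.

Step 22
Reactants: 30 methyl (2R)-3-[(tert-butyldiphenylsilyl)oxy]-2-methylpropanoate
Product: 31 (2R)-3-[(tert-butyldiphenylsilyl)oxy]-N-methoxy-N,2-dimethylpropanamide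
Conditions: MeNH(OMe)·HCl (1.5 equiv), i-PrMgCl (3 equiv), THF, −20 → 0 °C
Reagents that add atoms: N,O-dimethylhydroxylamine hydrochloride, CNOC.Cl
Why: Weinreb amidation of the ester by the magnesium amide at low temperature, conditions under which the α-methyl centre does not epimerise.

Step 23
Reactants: 27 (3R)-5-bromo-2,3-dimethylpent-1-ene; 31 (2R)-3-[(tert-butyldiphenylsilyl)oxy]-N-methoxy-N,2-dimethylpropanamide
Product: 33 (2R,6R)-1-[(tert-butyldiphenylsilyl)oxy]-2,6,7-trimethyloct-7-en-3-one, via Grignard reagent 32 (not isolated)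
Conditions: 27, Mg, THF, rt; then 31, THF, 0 °C; NH4Cl (aq)
Reagents that add atoms: none
Why: Grignard addition to the Weinreb amide stops at the ketone because the chelated tetrahedral intermediate collapses only on work-up.

Step 24
Reactants: 33 (2R,6R)-1-[(tert-butyldiphenylsilyl)oxy]-2,6,7-trimethyloct-7-en-3-one
Product: 34 tert-butyl{[(2S,6R)-2,6,7-trimethyl-3-methylideneoct-7-en-1-yl]oxy}diphenylsilane
Conditions: Cp2Ti(μ-Cl)(μ-CH2)AlMe2, pyridine, THF/toluene, −40 °C → rt
Reagents that add atoms: Tebbe reagent, C[Al-]1(C)C[Ti]([Cl+]1)(C2C=CC=C2)C2C=CC=C2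
Why: Tebbe methylenation (titanium methylidene [2+2]/retro-[2+2]) is non-basic, so the α-methyl centre is not epimerised and the β-silyloxy group is not eliminated (the descriptor changes only through priority order).

Step 25
Reactants: 34 tert-butyl{[(2S,6R)-2,6,7-trimethyl-3-methylideneoct-7-en-1-yl]oxy}diphenylsilane
Product: 35 (2S,6R)-2,6,7-trimethyl-3-methylideneoct-7-en-1-ol
Conditions: Bu4NF, THF, rt
Reagents that add atoms: none
Why: Fluoride cleavage of the silyl ether frees the primary alcohol.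

Step 26
Reactants: 35 (2S,6R)-2,6,7-trimethyl-3-methylideneoct-7-en-1-ol
Product: 36 (2S,6R)-2,6,7-trimethyl-3-methylideneoct-7-en-1-yl 4-methylbenzenesulfonate
Conditions: TsCl, Et3N, DMAP (cat.), CH2Cl2, 0 °C → rt
Reagents that add atoms: 4-methylbenzenesulfonyl chloride, Cc1ccc(cc1)S(Cl)(=O)=O
Why: Sulfonylation turns the primary alcohol into the electrophile for the sp3–sp3 coupling.

Step 27
Reactants: 30 methyl (2R)-3-[(tert-butyldiphenylsilyl)oxy]-2-methylpropanoate
Product: 37 (2S)-3-[(tert-butyldiphenylsilyl)oxy]-2-methylpropan-1-ol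
Conditions: i-Bu2AlH (2.2 equiv), CH2Cl2, −78 → 0 °C
Reagents that add atoms: none
Why: Hydride reduction of the ester to the primary alcohol; using the ester arm here and the hydroxyl arm in step 26 gives the two C4 units opposite orientation, as the target needs.

Step 28
Reactants: 37 (2S)-3-[(tert-butyldiphenylsilyl)oxy]-2-methylpropan-1-ol
Product: 38 [(2R)-3-bromo-2-methylpropoxy](tert-butyl)diphenylsilane
Conditions: CBr4, PPh3, CH2Cl2, 0 °C
Reagents that add atoms: carbon tetrabromide, BrC(Br)(Br)Br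
Why: Appel bromination at the primary carbon, with no change at the stereocentre.

Step 29
Reactants: 38 [(2R)-3-bromo-2-methylpropoxy](tert-butyl)diphenylsilane; 36 (2S,6R)-2,6,7-trimethyl-3-methylideneoct-7-en-1-yl 4-methylbenzenesulfonate
Product: 40 tert-butyldiphenyl{[(2S,5R,9R)-2,5,9,10-tetramethyl-6-methylideneundec-10-en-1-yl]oxy}silane, via Grignard reagent 39 (not isolated)
Conditions: 38, Mg, THF, rt; then 36, Li2CuCl4 (5 mol%), THF, −78 °C → rt
Reagents that add atoms: none
Why: Copper-catalysed Kochi-type sp3–sp3 cross-coupling of a primary Grignard reagent with a primary tosylate joins the two Roche-derived units at CH2–CH2 without involving either stereocentre.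

Step 30
Reactants: 40 tert-butyldiphenyl{[(2S,5R,9R)-2,5,9,10-tetramethyl-6-methylideneundec-10-en-1-yl]oxy}silane
Product: 41 (2S,5R,9R)-2,5,9,10-tetramethyl-6-methylideneundec-10-en-1-ol
Conditions: Bu4NF, THF, rt
Reagents that add atoms: none
Why: Fluoride cleavage of the silyl ether frees the primary alcohol.

Step 31
Reactants: 41 (2S,5R,9R)-2,5,9,10-tetramethyl-6-methylideneundec-10-en-1-ol
Product: 42 1-phenyl-5-{[(2S,5R,9R)-2,5,9,10-tetramethyl-6-methylideneundec-10-en-1-yl]sulfanyl}-1H-tetrazole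
Conditions: 1-phenyl-1H-tetrazole-5-thiol, PPh3, diisopropyl azodicarboxylate, THF, 0 °C → rt
Reagents that add atoms: 1-phenyl-1H-tetrazole-5-thiol, Sc1nnnn1-c1ccccc1
Why: Mitsunobu thioetherification of the primary alcohol by SN2 at CH2, away from the stereocentre.

Step 32
Reactants: 42 1-phenyl-5-{[(2S,5R,9R)-2,5,9,10-tetramethyl-6-methylideneundec-10-en-1-yl]sulfanyl}-1H-tetrazole
Product: 43 1-phenyl-5-{[(2S,5R,9R)-2,5,9,10-tetramethyl-6-methylideneundec-10-en-1-yl]sulfonyl}-1H-tetrazole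
Conditions: (NH4)6Mo7O24·4H2O (10 mol%), 30% H2O2, EtOH, 0 °C → rt
Reagents that add atoms: hydrogen peroxide, OO
Why: Molybdate-catalysed sulfide-to-sulfone oxidation is chemoselective for sulfur over the two unactivated 1,1-disubstituted alkenes.

Step 33
Reactants: 23 (2S,5R)-2-ethenyl-2-methyl-5-[(4R)-3,3,4-trimethylcyclohex-1-en-1-yl]hexanal; 43 1-phenyl-5-{[(2S,5R,9R)-2,5,9,10-tetramethyl-6-methylideneundec-10-en-1-yl]sulfonyl}-1H-tetrazole
Product: 44 (4R)-1-[(2R,5S,6E,8S,11R,15R)-5-ethenyl-5,8,11,15,16-pentamethyl-12-methylideneheptadeca-6,16-dien-2-yl]-3,3,4-trimethylcyclohex-1-ene (CNP0321027.1)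
Conditions: KN(SiMe3)2 added to 23 + 43, DME, −60 °C → rt
Reagents that add atoms: none
Why: Julia–Kocienski olefination; the sulfonyl carbanion adds to the non-enolisable aldehyde, and Smiles rearrangement with loss of SO2 and tetrazolone gives the E-alkene (phenyltetrazolyl sulfone, potassium base and an α-branched aldehyde favour E) with both neighbouring stereocentres untouched.

## Compound list

1 | propanal | CCC=O | starting material
2 | but-3-en-2-one (methyl vinyl ketone) | CC(=O)C=C | starting material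
3 | (2R)-2-methyl-5-oxohexanal | O=C[C@H](C)CCC(C)=O | intermediate
4 | (4R)-4-methylcyclohex-2-en-1-one | O=C1C=C[C@H](C)CC1 | intermediate
5 | trimethyl{[(3S,4R)-3,4-dimethylcyclohex-1-en-1-yl]oxy}silane | C[Si](C)(C)OC1=C[C@@H](C)[C@H](C)CC1 | intermediate
6 | (4R)-3,4-dimethylcyclohex-2-en-1-one | O=C1C=C(C)[C@H](C)CC1 | intermediate
7 | lithium (4R)-3,3,4-trimethylcyclohex-1-en-1-olate | [Li]OC1=CC(C)(C)[C@H](C)CC1 | intermediate (not isolated)
8 | (4R)-3,3,4-trimethylcyclohex-1-en-1-yl trifluoromethanesulfonate | O=S(=O)(OC1=CC(C)(C)[C@H](C)CC1)C(F)(F)F | intermediate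
9 | trimethyl[(4R)-3,3,4-trimethylcyclohex-1-en-1-yl]stannane | C[Sn](C)(C)C1=CC(C)(C)[C@H](C)CC1 | intermediate
10 | tert-butyl (2E)-but-2-enoate | C/C=C/C(=O)OC(C)(C)C | starting material
11 | tert-butyl (3R)-3-(4,4,5,5-tetramethyl-1,3,2-dioxaborolan-2-yl)butanoate | CC(C)(C)OC(=O)C[C@@H](C)B1OC(C)(C)C(C)(C)O1 | intermediate
12 | [(4R)-3,3,4-trimethylcyclohex-1-en-1-yl]lithium | [Li]C1=CC(C)(C)[C@H](C)CC1 | intermediate (not isolated)
13 | lithium [(2R)-4-tert-butoxy-4-oxobutan-2-yl](pinacolato)[(4R)-3,3,4-trimethylcyclohex-1-en-1-yl]borate | [Li+].CC(C)(C)OC(=O)C[C@@H](C)[B-]1(OC(C)(C)C(C)(C)O1)C2=CC(C)(C)[C@H](C)CC2 | intermediate (not isolated)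
14 | tert-butyl (3R)-3-[(4R)-3,3,4-trimethylcyclohex-1-en-1-yl]butanoate | CC(C)(C)OC(=O)C[C@@H](C)C1=CC(C)(C)[C@H](C)CC1 | intermediate
15 | (3R)-3-[(4R)-3,3,4-trimethylcyclohex-1-en-1-yl]butan-1-ol | OCC[C@@H](C)C1=CC(C)(C)[C@H](C)CC1 | intermediate
16 | (4R)-1-[(2R)-4-iodobutan-2-yl]-3,3,4-trimethylcyclohex-1-ene | ICC[C@@H](C)C1=CC(C)(C)[C@H](C)CC1 | intermediate
17 | (4R)-1-[(2R)-hex-5-yn-2-yl]-3,3,4-trimethylcyclohex-1-ene | C#CCC[C@@H](C)C1=CC(C)(C)[C@H](C)CC1 | intermediate
18 | dimethyl{(1E,5R)-2-methyl-5-[(4R)-3,3,4-trimethylcyclohex-1-en-1-yl]hex-1-en-1-yl}alumane | C[Al](C)/C=C(\C)CC[C@@H](C)C1=CC(C)(C)[C@H](C)CC1 | intermediate (not isolated)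
19 | (2E,6R)-3-methyl-6-[(4R)-3,3,4-trimethylcyclohex-1-en-1-yl]hept-2-en-1-ol | OC/C=C(\C)CC[C@@H](C)C1=CC(C)(C)[C@H](C)CC1 | intermediate
20 | [(2S,3S)-3-methyl-3-{(3R)-3-[(4R)-3,3,4-trimethylcyclohex-1-en-1-yl]butyl}oxiran-2-yl]methanol | OC[C@@H]1O[C@@]1(C)CC[C@@H](C)C2=CC(C)(C)[C@H](C)CC2 | intermediate
21 | (2R,3S)-3-methyl-3-{(3R)-3-[(4R)-3,3,4-trimethylcyclohex-1-en-1-yl]butyl}oxirane-2-carbaldehyde | O=C[C@@H]1O[C@@]1(C)CC[C@@H](C)C2=CC(C)(C)[C@H](C)CC2 | intermediate
22 | (2S,3S)-3-ethenyl-2-methyl-2-{(3R)-3-[(4R)-3,3,4-trimethylcyclohex-1-en-1-yl]butyl}oxirane | C=C[C@@H]1O[C@@]1(C)CC[C@@H](C)C2=CC(C)(C)[C@H](C)CC2 | intermediate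
23 | (2S,5R)-2-ethenyl-2-methyl-5-[(4R)-3,3,4-trimethylcyclohex-1-en-1-yl]hexanal | C=C[C@@](C)(C=O)CC[C@@H](C)C1=CC(C)(C)[C@H](C)CC1 | intermediate
24 | lithium [(2R)-4-tert-butoxy-4-oxobutan-2-yl](pinacolato)(prop-1-en-2-yl)borate | [Li+].CC(C)(C)OC(=O)C[C@@H](C)[B-]1(OC(C)(C)C(C)(C)O1)C(C)=C | intermediate (not isolated)
25 | tert-butyl (3R)-3,4-dimethylpent-4-enoate | CC(C)(C)OC(=O)C[C@@H](C)C(C)=C | intermediate
26 | (3R)-3,4-dimethylpent-4-en-1-ol | OCC[C@@H](C)C(C)=C | intermediate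
27 | (3R)-5-bromo-2,3-dimethylpent-1-ene | BrCC[C@@H](C)C(C)=C | intermediate
28 | methyl 2-(hydroxymethyl)prop-2-enoate | C=C(CO)C(=O)OC | starting material
29 | methyl (2R)-3-hydroxy-2-methylpropanoate | COC(=O)[C@H](C)CO | intermediate
30 | methyl (2R)-3-[(tert-butyldiphenylsilyl)oxy]-2-methylpropanoate | COC(=O)[C@H](C)CO[Si](c1ccccc1)(c1ccccc1)C(C)(C)C | intermediate
31 | (2R)-3-[(tert-butyldiphenylsilyl)oxy]-N-methoxy-N,2-dimethylpropanamide | CON(C)C(=O)[C@H](C)CO[Si](c1ccccc1)(c1ccccc1)C(C)(C)C | intermediate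
32 | [(3R)-3,4-dimethylpent-4-en-1-yl]magnesium bromide | Br[Mg]CC[C@@H](C)C(C)=C | intermediate (not isolated)
33 | (2R,6R)-1-[(tert-butyldiphenylsilyl)oxy]-2,6,7-trimethyloct-7-en-3-one | CC(C)(C)[Si](c1ccccc1)(c1ccccc1)OC[C@@H](C)C(=O)CC[C@@H](C)C(C)=C | intermediate
34 | tert-butyl{[(2S,6R)-2,6,7-trimethyl-3-methylideneoct-7-en-1-yl]oxy}diphenylsilane | CC(C)(C)[Si](c1ccccc1)(c1ccccc1)OC[C@@H](C)C(=C)CC[C@@H](C)C(C)=C | intermediate
35 | (2S,6R)-2,6,7-trimethyl-3-methylideneoct-7-en-1-ol | OC[C@@H](C)C(=C)CC[C@@H](C)C(C)=C | intermediate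
36 | (2S,6R)-2,6,7-trimethyl-3-methylideneoct-7-en-1-yl 4-methylbenzenesulfonate | Cc1ccc(cc1)S(=O)(=O)OC[C@@H](C)C(=C)CC[C@@H](C)C(C)=C | intermediate
37 | (2S)-3-[(tert-butyldiphenylsilyl)oxy]-2-methylpropan-1-ol | OC[C@H](C)CO[Si](c1ccccc1)(c1ccccc1)C(C)(C)C | intermediate
38 | [(2R)-3-bromo-2-methylpropoxy](tert-butyl)diphenylsilane | BrC[C@H](C)CO[Si](c1ccccc1)(c1ccccc1)C(C)(C)C | intermediate
39 | {(2R)-3-[(tert-butyldiphenylsilyl)oxy]-2-methylpropyl}magnesium bromide | Br[Mg]C[C@H](C)CO[Si](c1ccccc1)(c1ccccc1)C(C)(C)C | intermediate (not isolated)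
40 | tert-butyldiphenyl{[(2S,5R,9R)-2,5,9,10-tetramethyl-6-methylideneundec-10-en-1-yl]oxy}silane | CC(C)(C)[Si](c1ccccc1)(c1ccccc1)OC[C@@H](C)CC[C@@H](C)C(=C)CC[C@@H](C)C(C)=C | intermediate
41 | (2S,5R,9R)-2,5,9,10-tetramethyl-6-methylideneundec-10-en-1-ol | OC[C@@H](C)CC[C@@H](C)C(=C)CC[C@@H](C)C(C)=C | intermediate
42 | 1-phenyl-5-{[(2S,5R,9R)-2,5,9,10-tetramethyl-6-methylideneundec-10-en-1-yl]sulfanyl}-1H-tetrazole | S(C[C@@H](C)CC[C@@H](C)C(=C)CC[C@@H](C)C(C)=C)c1nnnn1-c1ccccc1 | intermediate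
43 | 1-phenyl-5-{[(2S,5R,9R)-2,5,9,10-tetramethyl-6-methylideneundec-10-en-1-yl]sulfonyl}-1H-tetrazole | O=S(=O)(C[C@@H](C)CC[C@@H](C)C(=C)CC[C@@H](C)C(C)=C)c1nnnn1-c1ccccc1 | intermediate
44 | (4R)-1-[(2R,5S,6E,8S,11R,15R)-5-ethenyl-5,8,11,15,16-pentamethyl-12-methylideneheptadeca-6,16-dien-2-yl]-3,3,4-trimethylcyclohex-1-ene | C=C[C@@](C)(/C=C/[C@@H](C)CC[C@@H](C)C(=C)CC[C@@H](C)C(=C)C)CC[C@@H](C)C1=CC(C)(C)[C@H](C)CC1 | target

## Step count and weak points

Total step count: 33. Longest linear sequence: 16 steps (steps 1–6, 8–16 and 33).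

The three steps most likely to fail:

**Step 8 (Zweifel olefination with the hindered cyclohexenyllithium).** The alkene carbon that must be iodinated sits next to the CMe2 group, and the organolithium could also attack the tert-butyl ester. The fallback sets out from triflate 8 and comes back at ester 14. Triflate 8 is coupled (Suzuki–Miyaura, Pd(dppf)Cl2, K3PO4, dioxane/water) with tert-butyl (2Z)-3-(4,4,5,5-tetramethyl-1,3,2-dioxaborolan-2-yl)but-2-enoate F1, itself made by CuCl/Xantphos-catalysed syn-borylation of tert-butyl but-2-ynoate with B2pin2 and MeOH. This gives the dienoate tert-butyl (2E)-3-[(4R)-3,3,4-trimethylcyclohex-1-en-1-yl]but-2-enoate F2. A copper hydride asymmetric 1,4-reduction (Cu(OAc)2, chiral bisphosphine, polymethylhydrosiloxane, t-BuOH, toluene) then sets the CH(Me) centre under catalyst control instead of by boron-to-carbon transfer and delivers 14.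

**Step 16 (BF3 vinyl shift).** A hydride shift to the ketone, or capture of the tertiary cation by the ring alkene, could compete. The fallback sets out from allylic alcohol 19 and comes back at aldehyde 23; it migrates a siloxymethyl group instead of the vinyl group, so the enantiomeric epoxide is needed.
- Sharpless epoxidation of 19 with Ti(Oi-Pr)4 and D-(−)-diethyl tartrate gives [(2R,3R)-3-methyl-3-{(3R)-3-[(4R)-3,3,4-trimethylcyclohex-1-en-1-yl]butyl}oxiran-2-yl]methanol F3.
- Silylation (t-BuMe2SiCl, imidazole) gives tert-butyldimethyl{[(2R,3R)-3-methyl-3-{(3R)-3-[(4R)-3,3,4-trimethylcyclohex-1-en-1-yl]butyl}oxiran-2-yl]methoxy}silane F4.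
- The bulky Lewis acid MeAl(OAr)2 (Ar = 4-bromo-2,6-di-tert-butylphenyl), CH2Cl2, −78 °C, causes anti 1,2-migration of the siloxymethyl group to give (2R,5R)-2-({[tert-butyl(dimethyl)silyl]oxy}methyl)-2-methyl-5-[(4R)-3,3,4-trimethylcyclohex-1-en-1-yl]hexanal F5.
- Wittig methylenation gives tert-butyl({(2S,5R)-2-ethenyl-2-methyl-5-[(4R)-3,3,4-trimethylcyclohex-1-en-1-yl]hexyl}oxy)dimethylsilane F6.
- Bu4NF gives (2S,5R)-2-ethenyl-2-methyl-5-[(4R)-3,3,4-trimethylcyclohex-1-en-1-yl]hexan-1-ol F7, and Dess–Martin oxidation gives 23.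

**Step 29 (copper-catalysed sp3–sp3 coupling of two β-branched partners).** SN2 may be slow, with elimination or homocoupling competing. The fallback sets out from bromide 38 and tosylate 36 and comes back at silyl ether 40; it replaces the Grignard by a sulfone-stabilised carbanion. Bromide 38 and PhSO2Na in DMF give {[(2R)-3-(benzenesulfonyl)-2-methylpropyl]oxy}(tert-butyl)diphenylsilane F8. Tosylate 36 and NaI in acetone give (2S,6R)-1-iodo-2,6,7-trimethyl-3-methylideneoct-7-ene F9. Lithiated F8 (n-BuLi, THF/DMPU, −78 °C) is alkylated by F9 to give {[(2R,5R,9R)-3-(benzenesulfonyl)-2,5,9,10-tetramethyl-6-methylideneundec-10-en-1-yl]oxy}(tert-butyl)diphenylsilane F10 (both C-3 epimers). Reductive desulfonylation (Na/Hg, Na2HPO4, MeOH, −20 °C) then gives 40.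

Further compounds

F1 | step 8 | tert-butyl (2Z)-3-(4,4,5,5-tetramethyl-1,3,2-dioxaborolan-2-yl)but-2-enoate | C/C(=C\C(=O)OC(C)(C)C)B1OC(C)(C)C(C)(C)O1
F2 | step 8 | tert-butyl (2E)-3-[(4R)-3,3,4-trimethylcyclohex-1-en-1-yl]but-2-enoate | C/C(=C\C(=O)OC(C)(C)C)C1=CC(C)(C)[C@H](C)CC1
F3 | step 16 | [(2R,3R)-3-methyl-3-{(3R)-3-[(4R)-3,3,4-trimethylcyclohex-1-en-1-yl]butyl}oxiran-2-yl]methanol | OC[C@H]1O[C@]1(C)CC[C@@H](C)C2=CC(C)(C)[C@H](C)CC2
F4 | step 16 | tert-butyldimethyl{[(2R,3R)-3-methyl-3-{(3R)-3-[(4R)-3,3,4-trimethylcyclohex-1-en-1-yl]butyl}oxiran-2-yl]methoxy}silane | CC(C)(C)[Si](C)(C)OC[C@H]1O[C@]1(C)CC[C@@H](C)C2=CC(C)(C)[C@H](C)CC2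
F5 | step 16 | (2R,5R)-2-({[tert-butyl(dimethyl)silyl]oxy}methyl)-2-methyl-5-[(4R)-3,3,4-trimethylcyclohex-1-en-1-yl]hexanal | CC(C)(C)[Si](C)(C)OC[C@](C)(C=O)CC[C@@H](C)C1=CC(C)(C)[C@H](C)CC1
F6 | step 16 | tert-butyl({(2S,5R)-2-ethenyl-2-methyl-5-[(4R)-3,3,4-trimethylcyclohex-1-en-1-yl]hexyl}oxy)dimethylsilane | CC(C)(C)[Si](C)(C)OC[C@](C)(C=C)CC[C@@H](C)C1=CC(C)(C)[C@H](C)CC1
F7 | step 16 | (2S,5R)-2-ethenyl-2-methyl-5-[(4R)-3,3,4-trimethylcyclohex-1-en-1-yl]hexan-1-ol | OC[C@](C)(C=C)CC[C@@H](C)C1=CC(C)(C)[C@H](C)CC1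
F8 | step 29 | {[(2R)-3-(benzenesulfonyl)-2-methylpropyl]oxy}(tert-butyl)diphenylsilane | O=S(=O)(C[C@H](C)CO[Si](c1ccccc1)(c1ccccc1)C(C)(C)C)c1ccccc1
F9 | step 29 | (2S,6R)-1-iodo-2,6,7-trimethyl-3-methylideneoct-7-ene | IC[C@@H](C)C(=C)CC[C@@H](C)C(C)=C
F10 | step 29 | {[(2R,5R,9R)-3-(benzenesulfonyl)-2,5,9,10-tetramethyl-6-methylideneundec-10-en-1-yl]oxy}(tert-butyl)diphenylsilane (both C-3 epimers) | CC(C)(C)[Si](c1ccccc1)(c1ccccc1)OC[C@@H](C)C(C[C@@H](C)C(=C)CC[C@@H](C)C(C)=C)S(=O)(=O)c1ccccc1
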